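**Retrosynthetic overview**

- The strategy rests on the hexasubstituted central benzene ring, whose carbons carry in sequence C1 indol-3-yl, C2 O, C3 O, C4 indol-3-yl, C5 O, C6 O. The run C6–C1–C2–C3 is a squarate unit carrying the 6-methoxyindole; the pair C4–C5 is an enol ether carrying the 5-oxygenated indole.
- Target ⇐ (O-debenzylation, N-deprotection, O-methylation) 2,5-bis(indolyl)-3,6-dimethoxyhydroquinone ⇐ thermal ring expansion of a 4-alkenyl-4-hydroxycyclobutenone. This forms C5–C6 and the central ring, the only ring made in the route; both indole bicycles are bought.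
- Cyclobutenone ⇐ 3-methoxy-4-indolylcyclobutenedione + 1-indolyl-2-methoxyvinyllithium (forms C3–C4). Dione ⇐ dimethyl squarate + 3-lithioindole. Vinyllithium ⇐ enol triflate of a 3-(methoxyacetyl)indole via the vinylstannane.

Key step: step 10

Remark: the vinyl nucleophile must carry lithium on the indole-bearing carbon (β to oxygen) and syn to methoxy, because the anti isomer would lose LiOMe to give the alkyne; the ring-expansion precursor is therefore made as the (Z)-enol ether, and this geometry is erased in the ring closure. SEM = 2-(trimethylsilyl)ethoxymethyl.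

**Route**

Step 1
Reactants: 1 6-methoxy-1H-indole
Product: 2 6-methoxy-1-SEM-indole
Conditions: NaH, SEMCl, DMF, 0 °C → rt
Reagents that add atoms: 2-(trimethylsilyl)ethoxymethyl chloride (SEMCl), C[Si](C)(C)CCOCCl
Why: N-alkylation (SN2) of the sodium indolide by the chloromethyl ether is clean at nitrogen in DMF, and the SEM group should later tolerate organolithiums, heat and carbonate base.

Step 2
Reactants: 2 6-methoxy-1-SEM-indole
Product: 3 3-bromo-6-methoxy-1-SEM-indole
Conditions: NBS (1.0 equiv), THF, −78 → 0 °C, dark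
Reagents that add atoms: N-bromosuccinimide, O=C1CCC(=O)N1Br
Why: Electrophilic aromatic bromination should go at C3, the most nucleophilic indole carbon, and one equivalent at low temperature spares the methoxy-activated benzo ring.

Step 3
Reactants: 3 3-bromo-6-methoxy-1-SEM-indole; 4 dimethyl squarate
Product: 6 racemic 4-hydroxy-2,3-dimethoxy-4-(6-methoxy-1-SEM-indol-3-yl)cyclobut-2-en-1-one, via 3-lithio-6-methoxy-1-SEM-indole 5 (not isolated)
Conditions: t-BuLi (2 equiv), THF, −78 °C; cannulate into 4, THF, −78 °C; aq. NH4Cl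
Reagents that add atoms: tert-butyllithium, [Li]C(C)(C)C (its lithium stays only in intermediate 5)
Why: Bromine–lithium exchange outruns lithium migration to C2 at −78 °C, and inverse addition of the aryllithium gives 1,2-addition to one squarate carbonyl (carbinol centre racemic and later destroyed).

Step 4
Reactants: 6 racemic 4-hydroxy-2,3-dimethoxy-4-(6-methoxy-1-SEM-indol-3-yl)cyclobut-2-en-1-one
Product: 7 3-methoxy-4-(6-methoxy-1-SEM-indol-3-yl)cyclobut-3-ene-1,2-dione
Conditions: 12 M HCl (cat.), CH2Cl2, rt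
Reagents that add atoms: water, O
Why: Acid ionises the tertiary, indole-stabilised carbinol, water enters at the methoxy-bearing allyl terminus and methanol leaves, which is the known transposition of squarate adducts to 3-alkoxy-4-arylcyclobutenediones.

Step 5
Reactants: 8 5-benzyloxy-1H-indole; 9 methoxyacetyl chloride
Product: 10 1-(5-benzyloxy-1H-indol-3-yl)-2-methoxyethan-1-one
Conditions: Et2AlCl (1.5 equiv), CH2Cl2, 0 °C; then 9, 0 °C
Reagents that add atoms: none
Why: Dialkylaluminium chloride mediated Friedel–Crafts acylation of N-unprotected indoles goes at C3 without N-acylation, and the mild Lewis acid should leave the benzyl ether intact.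

Step 6
Reactants: 10 1-(5-benzyloxy-1H-indol-3-yl)-2-methoxyethan-1-one
Product: 11 1-(5-benzyloxy-1-SEM-indol-3-yl)-2-methoxyethan-1-one
Conditions: NaH (1.05 equiv), SEMCl, DMF, 0 °C
Reagents that add atoms: 2-(trimethylsilyl)ethoxymethyl chloride (SEMCl), C[Si](C)(C)CCOCCl
Why: The N–H of a 3-acylindole is far more acidic than the ketone α-CH2, so one equivalent of base should give selective N-alkylation.

Step 7
Reactants: 11 1-(5-benzyloxy-1-SEM-indol-3-yl)-2-methoxyethan-1-one
Product: 12 (Z)-1-(5-benzyloxy-1-SEM-indol-3-yl)-2-methoxyethenyl trifluoromethanesulfonate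
Conditions: LiN(SiMe3)2, THF, −78 °C; PhNTf2, −78 °C → rt; aq. NH4Cl
Reagents that add atoms: N-phenylbis(trifluoromethanesulfonimide), O=S(=O)(N(c1ccccc1)S(=O)(=O)C(F)(F)F)C(F)(F)F
Why: Enolisation is possible only at the CH2OMe group, lithium chelation between enolate oxygen and methoxy together with avoidance of allylic strain against the indole should give the Z enolate, and O-sulfonylation (enol triflate formation) keeps that geometry.

Step 8
Reactants: 12 (Z)-1-(5-benzyloxy-1-SEM-indol-3-yl)-2-methoxyethenyl trifluoromethanesulfonate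
Product: 13 5-benzyloxy-3-[(Z)-2-methoxy-1-(trimethylstannyl)ethenyl]-1-SEM-indole
Conditions: (Me3Sn)2, Pd(PPh3)4 (cat.), LiCl, THF, 65 °C
Reagents that add atoms: hexamethylditin, C[Sn](C)(C)[Sn](C)(C)C
Why: Palladium-catalysed stannylation of enol triflates with a ditin (oxidative addition, transmetalation, reductive elimination) proceeds with retention of alkene geometry, so tin ends up cis to methoxy.

Step 9
Reactants: 13 5-benzyloxy-3-[(Z)-2-methoxy-1-(trimethylstannyl)ethenyl]-1-SEM-indole; 7 3-methoxy-4-(6-methoxy-1-SEM-indol-3-yl)cyclobut-3-ene-1,2-dione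
Product: 15 racemic 4-hydroxy-3-methoxy-2-(6-methoxy-1-SEM-indol-3-yl)-4-[(Z)-1-(5-benzyloxy-1-SEM-indol-3-yl)-2-methoxyethenyl]cyclobut-2-en-1-one, via 1-indolyl-2-methoxyvinyllithium 14 (not isolated)
Conditions: MeLi (1.05 equiv), THF, −78 °C; cannulate into 7, THF, −78 °C; aq. NH4Cl at −78 °C
Reagents that add atoms: methyllithium, [Li]C (its lithium stays only in intermediate 14)
Why: Tin–lithium exchange with retention gives the methoxy-chelated cis-β-alkoxyvinyllithium, which is stable at −78 °C, and 1,2-addition should occur at the carbonyl next to the methoxy-bearing ring carbon because the other carbonyl is deactivated as a vinylogous ester (carbinol centre racemic and destroyed in step 10).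

Step 10
Reactants: 15 racemic 4-hydroxy-3-methoxy-2-(6-methoxy-1-SEM-indol-3-yl)-4-[(Z)-1-(5-benzyloxy-1-SEM-indol-3-yl)-2-methoxyethenyl]cyclobut-2-en-1-one
Product: 16 2-(5-benzyloxy-1-SEM-indol-3-yl)-5-(6-methoxy-1-SEM-indol-3-yl)-3,6-dimethoxybenzene-1,4-diol
Conditions: degassed toluene, 110 °C, Ar
Reagents that add atoms: none
Why: Heating breaks the C1–C4 bond of the cyclobutenone in a conrotatory 4π opening to a dienylketene, the sp carbon of the ketene then joins the CH(OMe) terminus of the vinyl arm in a 6π electrocyclisation, and enolisation of the cyclohexa-2,4-dienone delivers the hydroquinone; this is the Moore rearrangement of 4-alkenyl-4-hydroxycyclobutenones. The central benzene ring is closed by this thermal 6π electrocyclic closure (ketene carbon to enol ether carbon), helped by the indole nitrogen of the vinyl arm, which makes that terminus electron-rich. No stereocentre results: the carbinol centre and the alkene geometry of 15 are erased, and the transient sp3 CH(OMe) carbon is lost on tautomerisation. The step needs torquoselectivity, which the hydroxyl donor secures by turning outward so that the alkenyl arm points at the ketene, while the para placing of the two indoles was already fixed by the site of addition in step 9. The methoxy group lies on the inside of the closing terminus, which should slow but not stop closure because the sp ketene carbon carries no inward substituent and the ring opening is reversible. Oxygen must be excluded because 16 is an electron-rich hydroquinone.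

Step 11
Reactants: 16 2-(5-benzyloxy-1-SEM-indol-3-yl)-5-(6-methoxy-1-SEM-indol-3-yl)-3,6-dimethoxybenzene-1,4-diol
Product: 17 5-benzyloxy-3-[4-(6-methoxy-1-SEM-indol-3-yl)-2,3,5,6-tetramethoxyphenyl]-1-SEM-indole
Conditions: MeI (excess), K2CO3, degassed DMF, rt, Ar (crude 16 used at once)
Reagents that add atoms: iodomethane, CI
Why: Williamson O-methylation of the two phenoxides should be clean because both indole nitrogens are blocked and the SEM and benzyl groups are inert to carbonate.

Step 12
Reactants: 17 5-benzyloxy-3-[4-(6-methoxy-1-SEM-indol-3-yl)-2,3,5,6-tetramethoxyphenyl]-1-SEM-indole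
Product: 18 5-benzyloxy-3-[4-(6-methoxy-1H-indol-3-yl)-2,3,5,6-tetramethoxyphenyl]-1H-indole
Conditions: Bu4NF (excess), ethylenediamine, DMF, 80 °C
Reagents that add atoms: none
Why: Fluoride-induced fragmentation of the silylethyl aminal ether releases ethylene and formaldehyde from each nitrogen, and ethylenediamine traps the formaldehyde so that the N-hydroxymethyl stage does not persist.

Step 13
Reactants: 18 5-benzyloxy-3-[4-(6-methoxy-1H-indol-3-yl)-2,3,5,6-tetramethoxyphenyl]-1H-indole
Product: 19 3-[4-(6-methoxy-1H-indol-3-yl)-2,3,5,6-tetramethoxyphenyl]-1H-indol-5-ol (CNP0234672.0)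
Conditions: H2 (1 atm), 10% Pd/C, EtOAc–MeOH, rt
Reagents that add atoms: none
Why: Catalytic hydrogenolysis cleaves the benzylic C–O bond under conditions that leave indoles and aryl methyl ethers untouched, and it is placed last because the free 5-hydroxyindole is air-sensitive.

**Compound list**

1 | 6-methoxy-1H-indole | COc1ccc2cc[nH]c2c1 | starting material
2 | 6-methoxy-1-SEM-indole | COc1ccc2ccn(COCC[Si](C)(C)C)c2c1 | intermediate
3 | 3-bromo-6-methoxy-1-SEM-indole | COc1ccc2c(Br)cn(COCC[Si](C)(C)C)c2c1 | intermediate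
4 | dimethyl squarate (3,4-dimethoxycyclobut-3-ene-1,2-dione) | COC1=C(OC)C(=O)C1=O | starting material
5 | 3-lithio-6-methoxy-1-SEM-indole | COc1ccc2c([Li])cn(COCC[Si](C)(C)C)c2c1 | intermediate
6 | racemic 4-hydroxy-2,3-dimethoxy-4-(6-methoxy-1-SEM-indol-3-yl)cyclobut-2-en-1-one | COC1=C(OC)C(O)(c2cn(COCC[Si](C)(C)C)c3cc(OC)ccc23)C1=O | intermediate
7 | 3-methoxy-4-(6-methoxy-1-SEM-indol-3-yl)cyclobut-3-ene-1,2-dione | COC1=C(c2cn(COCC[Si](C)(C)C)c3cc(OC)ccc23)C(=O)C1=O | intermediate
8 | 5-benzyloxy-1H-indole | c1ccc(COc2ccc3[nH]ccc3c2)cc1 | starting material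
9 | methoxyacetyl chloride | COCC(Cl)=O | starting material
10 | 1-(5-benzyloxy-1H-indol-3-yl)-2-methoxyethan-1-one | COCC(=O)c1c[nH]c2ccc(OCc3ccccc3)cc12 | intermediate
11 | 1-(5-benzyloxy-1-SEM-indol-3-yl)-2-methoxyethan-1-one | COCC(=O)c1cn(COCC[Si](C)(C)C)c2ccc(OCc3ccccc3)cc12 | intermediate
12 | (Z)-1-(5-benzyloxy-1-SEM-indol-3-yl)-2-methoxyethenyl trifluoromethanesulfonate | CO/C=C(\OS(=O)(=O)C(F)(F)F)c1cn(COCC[Si](C)(C)C)c2ccc(OCc3ccccc3)cc12 | intermediate
13 | 5-benzyloxy-3-[(Z)-2-methoxy-1-(trimethylstannyl)ethenyl]-1-SEM-indole | CO/C=C(\[Sn](C)(C)C)c1cn(COCC[Si](C)(C)C)c2ccc(OCc3ccccc3)cc12 | intermediate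
14 | [1-(5-benzyloxy-1-SEM-indol-3-yl)-2-methoxyethenyl]lithium, lithium cis to methoxy | CO/C=C(\[Li])c1cn(COCC[Si](C)(C)C)c2ccc(OCc3ccccc3)cc12 | intermediate
15 | racemic 4-hydroxy-3-methoxy-2-(6-methoxy-1-SEM-indol-3-yl)-4-[(Z)-1-(5-benzyloxy-1-SEM-indol-3-yl)-2-methoxyethenyl]cyclobut-2-en-1-one | CO/C=C(\C1(O)C(OC)=C(c2cn(COCC[Si](C)(C)C)c3cc(OC)ccc23)C1=O)c1cn(COCC[Si](C)(C)C)c2ccc(OCc3ccccc3)cc12 | intermediate
16 | 2-(5-benzyloxy-1-SEM-indol-3-yl)-5-(6-methoxy-1-SEM-indol-3-yl)-3,6-dimethoxybenzene-1,4-diol | Oc1c(-c2cn(COCC[Si](C)(C)C)c3cc(OC)ccc23)c(OC)c(O)c(-c2cn(COCC[Si](C)(C)C)c3ccc(OCc4ccccc4)cc23)c1OC | intermediate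
17 | 5-benzyloxy-3-[4-(6-methoxy-1-SEM-indol-3-yl)-2,3,5,6-tetramethoxyphenyl]-1-SEM-indole | COc1c(-c2cn(COCC[Si](C)(C)C)c3cc(OC)ccc23)c(OC)c(OC)c(-c2cn(COCC[Si](C)(C)C)c3ccc(OCc4ccccc4)cc23)c1OC | intermediate
18 | 5-benzyloxy-3-[4-(6-methoxy-1H-indol-3-yl)-2,3,5,6-tetramethoxyphenyl]-1H-indole | COc1c(-c2c[nH]c3cc(OC)ccc23)c(OC)c(OC)c(-c2c[nH]c3ccc(OCc4ccccc4)cc23)c1OC | intermediate
19 | 3-[4-(6-methoxy-1H-indol-3-yl)-2,3,5,6-tetramethoxyphenyl]-1H-indol-5-ol (CNP0234672.0) | COc1ccc2c(-c3c(OC)c(OC)c(-c4c[nH]c5ccc(O)cc45)c(OC)c3OC)c[nH]c2c1 | target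

**Step count and risks**

Total step count: 13. Longest linear sequence: 9 steps (steps 1, 2, 3, 4, 9, 10, 11, 12, 13; the branch through steps 5–8 is equally long).

Steps most likely to fail:

1. Step 9. The vinyllithium may lose lithium methoxide to give the alkyne, or pass its lithium to the indole C2 position, before it reaches the dione. The donor indole on 7 may also let part of the reagent attack the vinylogous-ester carbonyl. Fallback (cross-coupling onto a preformed benzene ring; sets out from 3, comes back at 17): bromide 3 is lithiated as in step 3 and quenched with 2-isopropoxy-4,4,5,5-tetramethyl-1,3,2-dioxaborolane to give 6-methoxy-1-SEM-indol-3-yl pinacol boronate F1. Commercial 1,2,4,5-tetramethoxybenzene is dibrominated (Br2, CH2Cl2) to 1,4-dibromo-2,3,5,6-tetramethoxybenzene F2. Suzuki–Miyaura coupling of F1 with excess F2 (Pd(OAc)2, SPhos, K3PO4, toluene–water, 90 °C) should give 3-(4-bromo-2,3,5,6-tetramethoxyphenyl)-6-methoxy-1-SEM-indole F3. Indole 8 is N-protected (NaH, SEMCl) to 5-benzyloxy-1-SEM-indole F4, brominated with NBS to 5-benzyloxy-3-bromo-1-SEM-indole F5 and converted in the same way to 5-benzyloxy-1-SEM-indol-3-yl pinacol boronate F6. A second Suzuki–Miyaura coupling of F3 with F6 should give 17.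

2. Step 10. The 6π closure may be slow with the methoxy group on the inside of the closing terminus, which gives time for inward rotation of the hydroxyl (butenolide formation) and for autoxidation of the hydroquinone to quinone mixtures. Fallback (quinone assembly without the four-membered ring; sets out from 1 and 8, comes back at 18): acid-promoted conjugate addition of 1 to commercial 2,5-dichloro-1,4-benzoquinone (aq. HCl, THF), followed by DDQ reoxidation, should give 2,5-dichloro-3-(6-methoxy-1H-indol-3-yl)-1,4-benzoquinone F7. The same addition and reoxidation with 8 at the one remaining quinone C–H should give 2,5-dichloro-3-(6-methoxy-1H-indol-3-yl)-6-(5-benzyloxy-1H-indol-3-yl)-1,4-benzoquinone F8, with the indoles para. NaOMe in MeOH replaces both vinylogous acid chlorides to give the 2,5-dimethoxy-3,6-bis(indolyl)-1,4-benzoquinone F9. Na2S2O4 reduces it to 2-(5-benzyloxy-1H-indol-3-yl)-5-(6-methoxy-1H-indol-3-yl)-3,6-dimethoxybenzene-1,4-diol F10, and MeI with K2CO3 in acetone methylates the two phenols without touching the indole N–H, giving 18.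

3. Step 12. The fluoride-induced fragmentation may stall on one or both indole nitrogens, leaving mono-SEM or N-hydroxymethyl material. Fallback (two-stage Lewis acid and base cleavage; sets out from 17, comes back at 18): BF3·OEt2 in CH2Cl2 at 0 °C cleaves the silylethyl ethers to 5-benzyloxy-1-(hydroxymethyl)-3-{4-[1-(hydroxymethyl)-6-methoxyindol-3-yl]-2,3,5,6-tetramethoxyphenyl}indole F11, which should release formaldehyde on treatment with aqueous NH3 in MeOH to give 18.

**Further compounds**

F1 | step 9 | 6-methoxy-3-(4,4,5,5-tetramethyl-1,3,2-dioxaborolan-2-yl)-1-SEM-indole | COc1ccc2c(B3OC(C)(C)C(C)(C)O3)cn(COCC[Si](C)(C)C)c2c1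
F2 | step 9 | 1,4-dibromo-2,3,5,6-tetramethoxybenzene | COc1c(Br)c(OC)c(OC)c(Br)c1OC
F3 | step 9 | 3-(4-bromo-2,3,5,6-tetramethoxyphenyl)-6-methoxy-1-SEM-indole | COc1ccc2c(-c3c(OC)c(OC)c(Br)c(OC)c3OC)cn(COCC[Si](C)(C)C)c2c1
F4 | step 9 | 5-benzyloxy-1-SEM-indole | C[Si](C)(C)CCOCn1ccc2cc(OCc3ccccc3)ccc21
F5 | step 9 | 5-benzyloxy-3-bromo-1-SEM-indole | C[Si](C)(C)CCOCn1cc(Br)c2cc(OCc3ccccc3)ccc21
F6 | step 9 | 5-benzyloxy-3-(4,4,5,5-tetramethyl-1,3,2-dioxaborolan-2-yl)-1-SEM-indole | CC1(C)OB(c2cn(COCC[Si](C)(C)C)c3ccc(OCc4ccccc4)cc23)OC1(C)C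
F7 | step 10 | 2,5-dichloro-3-(6-methoxy-1H-indol-3-yl)-1,4-benzoquinone | COc1ccc2c(C3=C(Cl)C(=O)C=C(Cl)C3=O)c[nH]c2c1
F8 | step 10 | 2,5-dichloro-3-(6-methoxy-1H-indol-3-yl)-6-(5-benzyloxy-1H-indol-3-yl)-1,4-benzoquinone | COc1ccc2c(C3=C(Cl)C(=O)C(c4c[nH]c5ccc(OCc6ccccc6)cc45)=C(Cl)C3=O)c[nH]c2c1
F9 | step 10 | 2,5-dimethoxy-3-(6-methoxy-1H-indol-3-yl)-6-(5-benzyloxy-1H-indol-3-yl)-1,4-benzoquinone | COc1ccc2c(C3=C(OC)C(=O)C(c4c[nH]c5ccc(OCc6ccccc6)cc45)=C(OC)C3=O)c[nH]c2c1
F10 | step 10 | 2-(5-benzyloxy-1H-indol-3-yl)-5-(6-methoxy-1H-indol-3-yl)-3,6-dimethoxybenzene-1,4-diol | COc1ccc2c(-c3c(OC)c(O)c(-c4c[nH]c5ccc(OCc6ccccc6)cc45)c(OC)c3O)c[nH]c2c1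
F11 | step 12 | 5-benzyloxy-1-(hydroxymethyl)-3-{4-[1-(hydroxymethyl)-6-methoxyindol-3-yl]-2,3,5,6-tetramethoxyphenyl}indole | COc1c(-c2cn(CO)c3cc(OC)ccc23)c(OC)c(OC)c(-c2cn(CO)c3ccc(OCc4ccccc4)cc23)c1OC
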